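The cyclohexanone ring (C1 quaternary carbinol bearing C7H2OBz, C2 ketone, C3 methylene, C4–C6 oxygenated) is cut at C1–C6, because the array C2(=O)–C1(=C7)–C6H(OH) is a Morita–Baylis–Hillman pattern. One phosphine-catalysed cyclisation of an acyclic vinyl ketone–aldehyde closes the six-membered ring, creates C6 and leaves C7 as an exocyclic methylene onto which the new C6 hydroxyl later directs oxygen. The precursor, (2R,3R)-2-benzoyloxy-3-(tert-butyldimethylsilyloxy)-5-oxohept-6-enal, carries C4 and C5 unchanged from 2-deoxy-L-ribose; its enone is made directly from a Weinreb amide and its aldehyde is unveiled last, so no lactol-forming diol stage arises.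

Key step: step 7

Remark (numbering): ring atoms are C1 (quaternary carbinol), C2 (C=O), C3 (CH2), C4 (OH), C5 (OBz), C6 (OH); C7 is the exocyclic CH2OBz carbon; O4–O7 are the oxygens on these carbons; TBS = tert-butyldimethylsilyl.

Remark (configuration): 2-deoxy-L-ribose is (3R,4S); its C3 and C4 become ring C4 (R) and C5 (R) with no bond to either centre broken. The target needs O4/O5 cis, O5/O6 trans and C6–OH/C1–OH cis. The precursor and cyclisation-product structures are consistent with this and need no correction.

Remark (design): the enone is entered at the ketone oxidation level, because oxidising a hept-1-ene-3,7-diol would pass through a 1,5-hydroxy aldehyde that closes to a pyranose lactol and over-oxidises to the δ-lactone. The O4 silyl ether is kept as TBS: its bulk anchors the cyclisation transition state (O4 equatorial, O5 axial) and it is removable with acidic fluoride.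

Step 1
Reactants: 1 2-deoxy-L-ribose
Product: 2 2-deoxy-L-ribono-1,4-lactone [(4R,5S)-4-hydroxy-5-(hydroxymethyl)oxolan-2-one]
Conditions: Br2, H2O, rt, dark; concentrate
Reagents that add atoms: none
Why: Aqueous bromine oxidation of an aldose hemiacetal to the aldonolactone (hypobromite oxidation) is standard for 2-deoxypentoses, the product settling as the five-membered 1,4-lactone with both stereocentres untouched.

Step 2
Reactants: 2 2-deoxy-L-ribono-1,4-lactone; 3 tert-butyldimethylsilyl chloride
Product: 4 (4R,5S)-4-[(tert-butyldimethylsilyl)oxy]-5-{[(tert-butyldimethylsilyl)oxy]methyl}oxolan-2-one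
Conditions: TBSCl (2.5 equiv), imidazole, DMF, rt
Reagents that add atoms: tert-butyldimethylsilyl chloride, CC(C)(C)[Si](C)(C)Cl
Why: Silyl ether formation with TBSCl/imidazole protects both free hydroxyls, so that the lactone ring oxygen (the future O5) is the only oxygen left unsilylated.

Step 3
Reactants: 4 bis-TBS lactone; 5 N,O-dimethylhydroxylamine hydrochloride; 6 benzoyl chloride
Product: 8 (2S,3R)-1,3-bis[(tert-butyldimethylsilyl)oxy]-5-[methoxy(methyl)amino]-5-oxopentan-2-yl benzoate, via hydroxy Weinreb amide 7 (not isolated)
Conditions: Me(MeO)NMgCl [from MeNH(OMe)·HCl (1.6 equiv), i-PrMgCl (3.2 equiv)], THF, −20 → 0 °C; then BzCl (2.5 equiv), DMAP (cat.), 0 °C → rt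
Reagents that add atoms: N,O-dimethylhydroxylamine hydrochloride, CNOC.Cl; benzoyl chloride, O=C(Cl)c1ccccc1
Why: Weinreb aminolysis of a γ-lactone by the chloromagnesium amide opens the ring at the acyl–oxygen bond without touching C3 or C4, and the C4 magnesium alkoxide set free is O-acylated in the same flask before it can re-lactonise, which places the benzoate on exactly the oxygen that becomes O5.

Step 4
Reactants: 8 benzoate Weinreb amide; 9 vinylmagnesium bromide
Product: 10 (2S,3R)-1,3-bis[(tert-butyldimethylsilyl)oxy]-5-oxohept-6-en-2-yl benzoate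
Conditions: CH2=CHMgBr (1.5 equiv), THF, −40 → −15 °C; inverse quench into cold 1 M HCl
Reagents that add atoms: vinylmagnesium bromide, C=C[Mg]Br
Why: Weinreb ketone synthesis: the Grignard reagent adds once to the N-methoxy-N-methylamide through a stable magnesium chelate, which at low temperature should react well ahead of the hindered secondary benzoate, and the inverse acidic quench protonates the released hydroxylamine so that it cannot add to the vinyl ketone.

Step 5
Reactants: 10 bis-TBS vinyl ketone
Product: 11 (2S,3R)-3-[(tert-butyldimethylsilyl)oxy]-1-hydroxy-5-oxohept-6-en-2-yl benzoate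
Conditions: HF·pyridine, pyridine, THF, 0 °C
Reagents that add atoms: none
Why: Sterically controlled silyl ether cleavage: buffered HF·pyridine removes the primary TBS group far faster than the secondary one flanked by two substituents, and the weakly acidic medium should not promote benzoate migration to the new primary hydroxyl.

Step 6
Reactants: 11 primary alcohol
Product: 12 (2R,3R)-3-[(tert-butyldimethylsilyl)oxy]-1,5-dioxohept-6-en-2-yl benzoate (2-O-benzoyl-3-O-TBS-5-oxohept-6-enal)
Conditions: Dess–Martin periodinane, CH2Cl2, 0 °C → rt; used at once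
Reagents that add atoms: none
Why: Dess–Martin oxidation of the primary alcohol (drawn from the open form of its hemiketal equilibrium) gives the aldehyde without base, so the α-benzoyloxy stereocentre and the β-silyloxy group should survive.

Step 7
Reactants: 12 vinyl ketone–aldehyde
Product: 13 (1S,2R,6R)-6-[(tert-butyldimethylsilyl)oxy]-2-hydroxy-3-methylidene-4-oxocyclohexyl benzoate (ring C4 OTBS, C5 OBz, C6 OH trans to O5, C1=C7 exocyclic)
Conditions: PMe3 (0.3 equiv), t-AmOH, 0.02 M, 0 °C → rt
Reagents that add atoms: none
Why: PMe3 adds reversibly to C7 of the vinyl ketone to give a phosphonium enolate whose C1 attacks the C6 aldehyde, and proton transfer relayed by the alcohol solvent followed by E1cB loss of the phosphine regenerates the C1=C7 alkene. The closest known reaction type is the phosphine-catalysed intramolecular Morita–Baylis–Hillman cyclisation of enone–aldehydes to 2-methylene-3-hydroxycycloalkanones. The single ring is closed in the 6-(enolendo)-exo-trig mode, the C1–C6 bond forming with C1 and C2 of the enolate inside the ring and the aldehyde C=O outside. The new C6 stereocentre is controlled by C5: in the chair-like transition state the bulky O4 silyl ether sits equatorial, the cis C5 benzoate is therefore axial, and the aldehyde oxygen aligns anti to the C5–O dipole (polar Felkin–Anh/Cornforth alignment), which should give the 5,6-trans carbinol (C6 R in 13), while reversibility of the aldol step lets a minor aldolate return. The step needs ring closure to beat intermolecular Rauhut–Currier/MBH oligomerisation and needs C5 and the O4 silyl ether to survive, which high dilution, the six-membered tether and a neutral, non-basic phosphine in a non-adding tertiary alcohol secure. The trans-diaxial O5/O6 arrangement of the aldolate also holds the alkoxide away from the benzoate carbonyl, so acyl transfer is not expected to compete.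

Step 8
Reactants: 13 exocyclic enone; 14 tert-butyl hydroperoxide
Product: 15 (3S,4S,5S,6R)-6-[(tert-butyldimethylsilyl)oxy]-4-hydroxy-8-oxo-1-oxaspiro[2.5]octan-5-yl benzoate (C1/C7 spiro-epoxide, epoxide oxygen cis to C6–OH)
Conditions: Ti(OiPr)4 (1.1 equiv), t-BuOOH (2 equiv, in decane), 4 Å MS, CH2Cl2, −20 → 0 °C
Reagents that add atoms: tert-butyl hydroperoxide, CC(C)(C)OO
Why: Hydroxyl-directed epoxidation with a titanium alkoxide/alkyl hydroperoxide, a reaction type established for α-methylene-β-hydroxy carbonyl compounds: the C6 titanium alkoxide carries the peroxide and transfers oxygen within the complex to the face of C1=C7 on which O6 lies, which sets C1 (S) with the new C1–O bond cis to C6–OH.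

Step 9
Reactants: 15 spiro-epoxide; 16 benzoic acid
Product: 17 [(1S,2S,3S,4R)-3-(benzoyloxy)-4-[(tert-butyldimethylsilyl)oxy]-1,2-dihydroxy-6-oxocyclohexyl]methyl benzoate
Conditions: PhCO2H (2 equiv), Ti(OiPr)4 (1.5 equiv), CH2Cl2, rt
Reagents that add atoms: benzoic acid, O=C(O)c1ccccc1
Why: Titanium-mediated ring opening of a 2,3-epoxy alcohol by a carboxylic acid takes place at the distal epoxide carbon, here the unhindered primary C7, by SN2 attack, so the C1–O bond and the C1 configuration are retained and the tertiary C1 hydroxyl and the C7 benzoate appear together.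

Step 10
Reactants: 17 O4-TBS ether of the target
Product: 18 [(1S,2S,3R,4R)-3-(benzoyloxy)-1,2,4-trihydroxy-6-oxocyclohexyl]methyl benzoate (CNP0127041.1)
Conditions: 48% aq HF, MeCN, 0 °C → rt
Reagents that add atoms: none
Why: Acidic fluoride desilylation removes the secondary TBS ether while avoiding the basic conditions under which benzoate migration, β-elimination across C3–C4 or retro-aldol cleavage of the β-hydroxy ketone would be expected.

Compound list
1 | 2-deoxy-L-ribose [(3R,4S)-3,4,5-trihydroxypentanal, open-chain form] | O=CC[C@@H](O)[C@@H](O)CO | starting material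
2 | 2-deoxy-L-ribono-1,4-lactone [(4R,5S)-4-hydroxy-5-(hydroxymethyl)oxolan-2-one] | O=C1C[C@@H](O)[C@H](CO)O1 | intermediate
3 | tert-butyldimethylsilyl chloride | CC(C)(C)[Si](C)(C)Cl | starting material
4 | (4R,5S)-4-[(tert-butyldimethylsilyl)oxy]-5-{[(tert-butyldimethylsilyl)oxy]methyl}oxolan-2-one | O=C1C[C@@H](O[Si](C)(C)C(C)(C)C)[C@H](CO[Si](C)(C)C(C)(C)C)O1 | intermediate
5 | N,O-dimethylhydroxylamine hydrochloride | CNOC.Cl | starting material
6 | benzoyl chloride | O=C(Cl)c1ccccc1 | starting material
7 | (3R,4S)-3,5-bis[(tert-butyldimethylsilyl)oxy]-4-hydroxy-N-methoxy-N-methylpentanamide (present as its chloromagnesium alkoxide; not isolated) | CON(C)C(=O)C[C@@H](O[Si](C)(C)C(C)(C)C)[C@@H](O)CO[Si](C)(C)C(C)(C)C | intermediate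
8 | (2S,3R)-1,3-bis[(tert-butyldimethylsilyl)oxy]-5-[methoxy(methyl)amino]-5-oxopentan-2-yl benzoate | CON(C)C(=O)C[C@@H](O[Si](C)(C)C(C)(C)C)[C@@H](OC(=O)c1ccccc1)CO[Si](C)(C)C(C)(C)C | intermediate
9 | vinylmagnesium bromide | C=C[Mg]Br | starting material
10 | (2S,3R)-1,3-bis[(tert-butyldimethylsilyl)oxy]-5-oxohept-6-en-2-yl benzoate | C=CC(=O)C[C@@H](O[Si](C)(C)C(C)(C)C)[C@@H](OC(=O)c1ccccc1)CO[Si](C)(C)C(C)(C)C | intermediate
11 | (2S,3R)-3-[(tert-butyldimethylsilyl)oxy]-1-hydroxy-5-oxohept-6-en-2-yl benzoate | C=CC(=O)C[C@@H](O[Si](C)(C)C(C)(C)C)[C@@H](OC(=O)c1ccccc1)CO | intermediate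
12 | (2R,3R)-3-[(tert-butyldimethylsilyl)oxy]-1,5-dioxohept-6-en-2-yl benzoate | C=CC(=O)C[C@@H](O[Si](C)(C)C(C)(C)C)[C@@H](OC(=O)c1ccccc1)C=O | intermediate
13 | (1S,2R,6R)-6-[(tert-butyldimethylsilyl)oxy]-2-hydroxy-3-methylidene-4-oxocyclohexyl benzoate | C=C1C(=O)C[C@@H](O[Si](C)(C)C(C)(C)C)[C@@H](OC(=O)c2ccccc2)[C@@H]1O | intermediate
14 | tert-butyl hydroperoxide | CC(C)(C)OO | starting material
15 | (3S,4S,5S,6R)-6-[(tert-butyldimethylsilyl)oxy]-4-hydroxy-8-oxo-1-oxaspiro[2.5]octan-5-yl benzoate | C1O[C@@]12C(=O)C[C@@H](O[Si](C)(C)C(C)(C)C)[C@@H](OC(=O)c3ccccc3)[C@@H]2O | intermediate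
16 | benzoic acid | O=C(O)c1ccccc1 | starting material
17 | [(1S,2S,3S,4R)-3-(benzoyloxy)-4-[(tert-butyldimethylsilyl)oxy]-1,2-dihydroxy-6-oxocyclohexyl]methyl benzoate | O=C(OC[C@@]1(O)C(=O)C[C@@H](O[Si](C)(C)C(C)(C)C)[C@@H](OC(=O)c2ccccc2)[C@@H]1O)c1ccccc1 | intermediate
18 | [(1S,2S,3R,4R)-3-(benzoyloxy)-1,2,4-trihydroxy-6-oxocyclohexyl]methyl benzoate (CNP0127041.1) | O=C(OC[C@@]1(O)C(=O)C[C@@H](O)[C@@H](OC(=O)c2ccccc2)[C@@H]1O)c1ccccc1 | target

Total step count: 10. Longest linear sequence: 10 steps (1 → 18; the route is fully linear).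

Steps most likely to fail

1. Step 7 (key cyclisation). What may go wrong: intermolecular Rauhut–Currier/MBH oligomerisation of the unsubstituted vinyl ketone outrunning ring closure; enolisation of the α-benzoyloxy aldehyde with loss of the C5 configuration or β-elimination of silanol; insufficient facial selectivity at C6. Fallback (same C1–C6 bond, but a stoichiometric two-stage halo-aldol in place of nucleophilic catalysis): setting out from 12, Et2AlI (CH2Cl2, −78 °C) should add iodide to C7, and the aluminium enolate so formed should close onto the C6 aldehyde to give the iodomethyl ketol F1. Et3N (CH2Cl2, 0 °C) should then eliminate HI across C1–C7, and the route is rejoined at 13.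

2. Step 8 (directed epoxidation). What may go wrong: slow oxygen transfer to the electron-poor C1=C7 bond, leaving time for isopropoxide addition to the enone or a shift of the C5 benzoate onto the titanium-bound O6; incomplete facial delivery. Fallback (dihydroxylation in place of epoxidation and opening): setting out from 13, OsO4·TMEDA (1 equiv, CH2Cl2, −78 °C), whose oxo ligands accept a hydrogen bond from C6–OH, should add to the O6 face of C1=C7 and give the TMEDA-ligated osmate ester F2. Aqueous Na2SO3/THF should release the triol F3. BzCl (1.05 equiv) with 2,4,6-collidine in CH2Cl2 at −40 °C should acylate only the primary C7 hydroxyl, and the route is rejoined at 17, with 15 and step 9 bypassed.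

3. Step 4 (vinyl ketone formation). What may go wrong: competing attack of the Grignard reagent on the benzoate; conjugate addition of the released hydroxylamine to the new enone during quench. Fallback (vinylation at the aldehyde level in place of acyl substitution): setting out from 8, Cp2Zr(H)Cl (THF, rt) should reduce the Weinreb amide to the aldehyde F4 without touching the benzoate. CH2=CHMgBr at −78 °C should add to the aldehyde only and give the allylic alcohol F5 (C5 epimers, inconsequential). Dess–Martin oxidation should then give the vinyl ketone, and the route is rejoined at 10.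

Further compounds
F1 | step 7 | 6-[(tert-butyldimethylsilyl)oxy]-2-hydroxy-3-(iodomethyl)-4-oxocyclohexyl benzoate (C3 epimers; oxygen-bearing centres as in 13) | ICC1C(=O)C[C@@H](O[Si](C)(C)C(C)(C)C)[C@@H](OC(=O)c2ccccc2)[C@@H]1O
F2 | step 8 | cyclic osmate(VI) ester across O1/O7 of F3, TMEDA-ligated | O=[Os]1(=O)OC[C@@]2(O1)C(=O)C[C@@H](O[Si](C)(C)C(C)(C)C)[C@@H](OC(=O)c3ccccc3)[C@@H]2O.CN(C)CCN(C)C
F3 | step 8 | (1S,2S,3S,6R)-6-[(tert-butyldimethylsilyl)oxy]-2,3-dihydroxy-3-(hydroxymethyl)-4-oxocyclohexyl benzoate | OC[C@@]1(O)C(=O)C[C@@H](O[Si](C)(C)C(C)(C)C)[C@@H](OC(=O)c2ccccc2)[C@@H]1O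
F4 | step 4 | (2S,3R)-1,3-bis[(tert-butyldimethylsilyl)oxy]-5-oxopentan-2-yl benzoate | O=CC[C@@H](O[Si](C)(C)C(C)(C)C)[C@@H](OC(=O)c1ccccc1)CO[Si](C)(C)C(C)(C)C
F5 | step 4 | (2S,3R)-1,3-bis[(tert-butyldimethylsilyl)oxy]-5-hydroxyhept-6-en-2-yl benzoate (C5 epimers) | C=CC(O)C[C@@H](O[Si](C)(C)C(C)(C)C)[C@@H](OC(=O)c1ccccc1)CO[Si](C)(C)C(C)(C)C
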